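**Strategy.** The seven-membered ring (C4a–C5–C6–C7–C8–C9–C9a) is closed last by para–ortho' oxidative phenol coupling (C4a–C5) of a 1,4-diarylbutane, so the problem reduces to the C7/C8/C9 triad. The key step builds it through a temporary ring: the C9 oxygen and the benzylic C6, 1,4-related in that ring, are tied as a 2,5-diaryloxolane. A 5-exo cyclization of an α-alkoxybenzyl radical at C9 onto a C8 vinyl group forms C8–C9, converts the vinyl terminus into the C8 methyl, funnels both acetal epimers into one C9 configuration and sets C8 and C9 from C6/C7. The precursor is the O,S-acetal joining an anti-crotyl adduct of acetylsyringaldehyde to a 3,4,5-trimethoxybenzyl carbon.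

Key step: step 4

Remark: atom labels follow the target (C5 spiro carbon, C6 CH2, C7 and C8 CH(CH3), C9 CH(OAc), C4a and C9a aryl carbons); 4-acetoxy-3,5-dimethoxybenzaldehyde is taken as a catalogue compound (otherwise one acetylation of syringaldehyde).

Step 1
Reactants: 1 4-formyl-2,6-dimethoxyphenyl acetate; 2 (E)-crotylboronic acid pinacol ester
Product: 3 4-[(1S,2S)-1-hydroxy-2-methylbut-3-en-1-yl]-2,6-dimethoxyphenyl acetate
Conditions: (S)-TRIP [(S)-3,3'-bis(2,4,6-triisopropylphenyl)-1,1'-binaphthyl-2,2'-diyl hydrogen phosphate] (5 mol %), 4 Å MS, toluene, −30 °C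
Reagents that add atoms: none
Why: Chiral-phosphoric-acid-catalysed crotylboration runs through a closed chair transition state in which the (E)-boronate keeps its methyl equatorial (anti adduct) and the (S)-acid should open the Si face of the aldehyde, which sets C6 (S, a temporary centre) and C7 (S here, R in the target once C6 has lost its oxygen); the antipodal acid is used if the facial sense proves opposite.

Step 2
Reactants: 4 5-(chloromethyl)-1,2,3-trimethoxybenzene; 5 sodium benzenethiolate
Product: 6 1,2,3-trimethoxy-5-[(phenylsulfanyl)methyl]benzene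
Conditions: EtOH, rt
Reagents that add atoms: none
Why: SN2 displacement of a benzylic chloride by thiolate (thioether synthesis); no stereocenter is formed.

Step 3
Reactants: 6 1,2,3-trimethoxy-5-[(phenylsulfanyl)methyl]benzene; 3 4-[(1S,2S)-1-hydroxy-2-methylbut-3-en-1-yl]-2,6-dimethoxyphenyl acetate
Product: 8 4-[(1S,2S)-2-methyl-1-{[phenylsulfanyl(3,4,5-trimethoxyphenyl)methyl]oxy}but-3-en-1-yl]-2,6-dimethoxyphenyl acetate (both epimers at the acetal carbon C9), via 5-[chloro(phenylsulfanyl)methyl]-1,2,3-trimethoxybenzene 7 (not isolated)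
Conditions: NCS, CH2Cl2, 0 °C; then 3, iPr2NEt, 4 Å MS, 0 °C → rt
Reagents that add atoms: none
Why: S-chlorination and Pummerer-type shift give the α-chloro sulfide, whose aryl-stabilised thionium ion is trapped by the secondary alcohol (O,S-acetal formation) without an oxocarbenium ion ever being formed next to the alkene (no Prins closure); the acetal centre C9 forms as a mixture of epimers, which is irrelevant because it becomes a planar radical in step 4.

Step 4
Reactants: 8 4-[(1S,2S)-2-methyl-1-{[phenylsulfanyl(3,4,5-trimethoxyphenyl)methyl]oxy}but-3-en-1-yl]-2,6-dimethoxyphenyl acetate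
Product: 10 4-[(2S,3S,4S,5R)-3,4-dimethyl-5-(3,4,5-trimethoxyphenyl)oxolan-2-yl]-2,6-dimethoxyphenyl acetate, via α-alkoxybenzyl radical 9 (not isolated)
Conditions: Bu3SnH (slow addition), AIBN (cat.), benzene, 80 °C
Reagents that add atoms: none
Why: The tributyltin radical abstracts the phenylthio group and gives the planar α-alkoxybenzyl radical 9 at C9, so both acetal epimers converge on one intermediate; 9 adds to the internal vinyl carbon C8 and the resulting primary radical takes hydrogen from Bu3SnH, which forms the C8–C9 bond and turns the vinyl terminus into the C8 methyl group. The closest known reaction type is the tin-hydride cyclization of α-alkoxy radicals (2-oxahex-5-enyl radicals) from O,S- or O,Se-acetals to 2,3-disubstituted tetrahydrofurans. The only ring closed is the five-membered oxolane, in the 5-exo-trig mode. C8 is set by the chair-like transition state in which the C7 methyl and the C6 aryl group (trans to each other, from step 1) are both pseudo-equatorial, which should place the new C8 methyl trans to the C7 methyl; C9 is set by the preference of the substituent on the radical carbon for the pseudo-equatorial position, which should place the trimethoxyphenyl group cis to the C8 methyl (2,5-cis diaryl oxolane). The step needs 5-exo over 6-endo closure (the normal preference of these radicals), cyclization ahead of hydrogen transfer to the stabilised benzylic radical (secured by keeping the hydride concentration low) and the cis mode at C9 (secured by the all-equatorial chair, in which the two existing centres reinforce each other).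

Step 5
Reactants: 10 4-[(2S,3S,4S,5R)-3,4-dimethyl-5-(3,4,5-trimethoxyphenyl)oxolan-2-yl]-2,6-dimethoxyphenyl acetate
Product: 13 4-[(2R,3S,4R)-4-hydroxy-2,3-dimethyl-4-(3,4,5-trimethoxyphenyl)butyl]-2,6-dimethoxyphenol, via oxolanylphenol 11 (not isolated), via para-quinone methide 12 (not isolated)
Conditions: NaBH4 (excess, in portions), NaOH (0.5 M), EtOH/H2O, 80 °C
Reagents that add atoms: none
Why: Hydroxide cleaves the aryl acetate, the phenolate expels the ring oxygen as the C9 alkoxide to give para-quinone methide 12, and borohydride adds in the 1,6 sense at C6 (quinone methide reduction), so only the ether bond at the phenol-bearing benzylic carbon can open, C9 keeps its oxygen with retention and C7 and C8 are untouched.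

Step 6
Reactants: 13 4-[(2R,3S,4R)-4-hydroxy-2,3-dimethyl-4-(3,4,5-trimethoxyphenyl)butyl]-2,6-dimethoxyphenol
Product: 15 (1R,2S,3R)-4-(4-hydroxy-3,5-dimethoxyphenyl)-2,3-dimethyl-1-(3,4,5-trimethoxyphenyl)butyl acetate, via diacetate 14 (not isolated)
Conditions: Ac2O, DMAP (cat.), pyridine, CH2Cl2, rt; then pyrrolidine, 0 °C
Reagents that add atoms: acetic anhydride, CC(=O)OC(C)=O
Why: DMAP-catalysed acylation of both hydroxyl groups followed by chemoselective aminolysis of the far more electrophilic aryl acetate should leave the secondary benzylic acetate; no stereocenter is touched.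

Step 7
Reactants: 15 (1R,2S,3R)-4-(4-hydroxy-3,5-dimethoxyphenyl)-2,3-dimethyl-1-(3,4,5-trimethoxyphenyl)butyl acetate
Product: 17 (7R,8S,9R)-2,3,4,3',5'-pentamethoxy-7,8-dimethyl-4'-oxo-6,7,8,9-tetrahydrospiro[benzo[7]annulene-5,1'-cyclohexa[2,5]dien]-9-yl acetate (CNP0143674.1), via aryloxyiodane 16 (not isolated)
Conditions: PhI(OAc)2, (CF3)2CHOH, −20 → 0 °C
Reagents that add atoms: none
Why: Hypervalent-iodine oxidative dearomatization: ligand exchange at iodine and loss of iodobenzene give a phenoxenium ion that is attacked at its para carbon C5 by the ortho carbon C4a of the trimethoxyphenyl ring (para–ortho' phenol coupling, seven-membered ring), which should give the cross-conjugated spirodienone, whose spiro carbon is not stereogenic.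

**Compound list**

1 | 4-formyl-2,6-dimethoxyphenyl acetate | CC(=O)Oc1c(OC)cc(C=O)cc1OC | starting material
2 | (E)-crotylboronic acid pinacol ester | C/C=C/CB1OC(C)(C)C(C)(C)O1 | starting material
3 | 4-[(1S,2S)-1-hydroxy-2-methylbut-3-en-1-yl]-2,6-dimethoxyphenyl acetate | CC(=O)Oc1c(OC)cc(cc1OC)[C@@H](O)[C@@H](C)C=C | intermediate
4 | 5-(chloromethyl)-1,2,3-trimethoxybenzene | COc1cc(CCl)cc(OC)c1OC | starting material
5 | sodium benzenethiolate | [Na+].[S-]c1ccccc1 | starting material
6 | 1,2,3-trimethoxy-5-[(phenylsulfanyl)methyl]benzene | COc1cc(CSc2ccccc2)cc(OC)c1OC | intermediate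
7 | 5-[chloro(phenylsulfanyl)methyl]-1,2,3-trimethoxybenzene | COc1cc(C(Cl)Sc2ccccc2)cc(OC)c1OC | intermediate (not isolated)
8 | 4-[(1S,2S)-2-methyl-1-{[phenylsulfanyl(3,4,5-trimethoxyphenyl)methyl]oxy}but-3-en-1-yl]-2,6-dimethoxyphenyl acetate, both C9 epimers | COc1cc(cc(OC)c1OC)C(Sc1ccccc1)O[C@@H]([C@@H](C)C=C)c1cc(OC)c(OC(C)=O)c(OC)c1 | intermediate
9 | α-alkoxybenzyl radical (8 without the phenylthio group) | COc1cc(cc(OC)c1OC)[CH]O[C@@H]([C@@H](C)C=C)c1cc(OC)c(OC(C)=O)c(OC)c1 | intermediate (not isolated)
10 | 4-[(2S,3S,4S,5R)-3,4-dimethyl-5-(3,4,5-trimethoxyphenyl)oxolan-2-yl]-2,6-dimethoxyphenyl acetate | O1[C@@H](c2cc(OC)c(OC)c(OC)c2)[C@@H](C)[C@H](C)[C@H]1c1cc(OC)c(OC(C)=O)c(OC)c1 | intermediate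
11 | 4-[(2S,3S,4S,5R)-3,4-dimethyl-5-(3,4,5-trimethoxyphenyl)oxolan-2-yl]-2,6-dimethoxyphenol | O1[C@@H](c2cc(OC)c(OC)c(OC)c2)[C@@H](C)[C@H](C)[C@H]1c1cc(OC)c(O)c(OC)c1 | intermediate (not isolated)
12 | 4-[(2R,3S,4R)-4-hydroxy-2,3-dimethyl-4-(3,4,5-trimethoxyphenyl)butylidene]-2,6-dimethoxycyclohexa-2,5-dien-1-one | COC1=CC(=C[C@@H](C)[C@H](C)[C@@H](O)c2cc(OC)c(OC)c(OC)c2)C=C(OC)C1=O | intermediate (not isolated)
13 | 4-[(2R,3S,4R)-4-hydroxy-2,3-dimethyl-4-(3,4,5-trimethoxyphenyl)butyl]-2,6-dimethoxyphenol | COc1cc(C[C@@H](C)[C@H](C)[C@@H](O)c2cc(OC)c(OC)c(OC)c2)cc(OC)c1O | intermediate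
14 | 4-[(2R,3S,4R)-4-acetoxy-2,3-dimethyl-4-(3,4,5-trimethoxyphenyl)butyl]-2,6-dimethoxyphenyl acetate | COc1cc(C[C@@H](C)[C@H](C)[C@@H](OC(C)=O)c2cc(OC)c(OC)c(OC)c2)cc(OC)c1OC(C)=O | intermediate (not isolated)
15 | (1R,2S,3R)-4-(4-hydroxy-3,5-dimethoxyphenyl)-2,3-dimethyl-1-(3,4,5-trimethoxyphenyl)butyl acetate | COc1cc(C[C@@H](C)[C@H](C)[C@@H](OC(C)=O)c2cc(OC)c(OC)c(OC)c2)cc(OC)c1O | intermediate
16 | acetoxy(aryloxy)phenyliodane from 15 | COc1cc(C[C@@H](C)[C@H](C)[C@@H](OC(C)=O)c2cc(OC)c(OC)c(OC)c2)cc(OC)c1OI(OC(C)=O)c1ccccc1 | intermediate (not isolated)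
17 | (7R,8S,9R)-2,3,4,3',5'-pentamethoxy-7,8-dimethyl-4'-oxo-6,7,8,9-tetrahydrospiro[benzo[7]annulene-5,1'-cyclohexa[2,5]dien]-9-yl acetate | COC1=CC2(C=C(OC)C1=O)C[C@@H](C)[C@H](C)[C@@H](OC(C)=O)c1cc(OC)c(OC)c(OC)c12 | target

**Step count.** Total: 7 steps. Longest linear sequence: 6 steps (1 → 3 → 8 → 10 → 13 → 15 → 17).

**Steps most likely to fail**

Step 4. The stabilised benzylic radical may take hydrogen before it cyclizes, the ring closure may be reversible, or facial control at C9 may be weak so that the aryl group ends up trans to the C8 methyl. The fallback accepts the C9 epimer and corrects it at the esterification stage. It sets out from 8: the same cyclization then gives 4-[(2S,3S,4S,5S)-3,4-dimethyl-5-(3,4,5-trimethoxyphenyl)oxolan-2-yl]-2,6-dimethoxyphenyl acetate F1. NaBH4/NaOH as in step 5 opens it to 4-[(2R,3S,4S)-4-hydroxy-2,3-dimethyl-4-(3,4,5-trimethoxyphenyl)butyl]-2,6-dimethoxyphenol F2. A Mitsunobu reaction (PPh3, DIAD, AcOH, toluene, 0 °C) should then install the acetate with inversion at C9, acetic acid being far more acidic than the hindered phenol, and the route comes back at 15.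

Step 5. The phenolate may expel the C9 alkoxide too slowly at 80 °C, or the quinone methide may tautomerize to the C6=C7 styrene before hydride arrives, which would scramble C7. The fallback opens the ring through a cation instead of an anion. It sets out from 10: K2CO3 in MeOH at rt gives phenol 11, now isolated. Et3SiH and CF3CO2H in CH2Cl2 at −20 °C should then ionize only the C6–O bond, because the untwisted para-hydroxyl group stabilises a C6 cation far better than the twisted 4-methoxy group stabilises a C9 cation, and the silane reduces it. The route comes back at 13; no new compound is made.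

Step 7. The phenoxenium ion may be captured at C5 by solvent or acetate instead of by the arene, or the spirodienone may undergo acid-induced dienone–phenol rearrangement to the dibenzocyclooctadiene. The fallback is anodic oxidation of 15 (carbon anode, undivided cell, LiClO4, MeCN/(CF3)2CHOH, 2,6-lutidine, constant current), a known route from para-alkylphenols to spirodienones in which no acetate, iodane or free acid is present. It sets out from 15 and comes back at 17; no new compound is made.

**Further compounds**

F1 | step 4 | 4-[(2S,3S,4S,5S)-3,4-dimethyl-5-(3,4,5-trimethoxyphenyl)oxolan-2-yl]-2,6-dimethoxyphenyl acetate | O1[C@H](c2cc(OC)c(OC)c(OC)c2)[C@@H](C)[C@H](C)[C@H]1c1cc(OC)c(OC(C)=O)c(OC)c1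
F2 | step 4 | 4-[(2R,3S,4S)-4-hydroxy-2,3-dimethyl-4-(3,4,5-trimethoxyphenyl)butyl]-2,6-dimethoxyphenol | COc1cc(C[C@@H](C)[C@H](C)[C@H](O)c2cc(OC)c(OC)c(OC)c2)cc(OC)c1O
F0 | step 5 | none | none
F0 | step 7 | none | none
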